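The numbers are invented; the rest is arithmetic.

What is left at the end is what you count: each link removes 2 ends, and the ends still there, dead ones included, make the chains. So chain length = total ends charged / (total ends charged − 2[links]).

the same everywhere: first end groups 0.80 M; time 3.0 h

| run | second end groups |
|---|---|
| alder | 0.800 M |
| elm | 0.400 M |

    first end groups → decomposition product (k1 = 2.3 × 10⁻⁷ s⁻¹)
    second end groups → decomposed reagent (k2 = 2.9 × 10⁻⁴ s⁻¹)
    first end groups + second end groups ⇌ links (K3 = 25 L mol⁻¹, k3 = 0.0035 L mol⁻¹ s⁻¹)

1. which of the two ends with the longer chains by the average number of monomer units in a chain (unreacted monomers counted as chains of one) ("neither" if they lie within 10%) (alder / elm / neither)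
2. average number of monomer units in a chain (unreacted monomers counted as chains of one) at the end, alder
3. average number of monomer units in a chain (unreacted monomers counted as chains of one) at the end, elm

- each molecule carries two end groups: a chain counts once for every two ends that are left, dead ends included; the units are half of the end groups of the two monomers charged
- run time (alder): 3.0 h

You can drop step 1: its half-life of 35 d is far longer than the run. So [first end groups] = their charge − [links].

In alder, forward linking starts 9.7 times as fast as the loss of second end groups. [second end groups] cancels from that ratio, so elm starts at the same 9.66. I therefore start from equilibrium without loss, which gives S = 0.640 M of links in alder and 0.366 M in elm.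

After that, take free second end groups in a steady state. A link that opens frees one, which either relinks or dies, and the dying share is the loss constant over the sum of the loss constant and the linking constant times [first end groups]. Links then fall at the opening rate times that share, and integrating this gives

m ln(S/[links]) − (S − [links]) = g t.

Here m is the first end groups charged plus the loss constant over the linking constant, 0.883 M. And g is the leak, the loss constant over the equilibrium constant, 0.0418 M h⁻¹.

Expanding the logarithm to second order, I get [links] of 0.450 M in alder and 0.293 M in elm. The lengths are then 2.29 and 1.95, so alder is longer than elm by more than the margin.

The forecast gives alder, with 2.35 and 1.75, on the ground that “its balanced charge supplies more second end groups”.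

The flask gives 2.35 for alder and 1.84 for elm, so alder has the longer chains. Alder lies above my figure and elm below it. Alder's links stand at 57.5% of the first end groups charged after 3.00 h, where I had 56.2%. Read later, alder holds links at 30.6% after 12.0 h, and the leak, solved for time, puts that level at 10.8 h.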